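**Plan**

- Retrosynthesis: the two silyl ethers come off first, and the C4–H is traced back to a C4 carbamate nitrogen (helper). Ring C is then cut in one operation at C4–C4a and C2–C3, leaving benzyl N-vinylcarbamate (C3–C4) and an O-aryl O-pivaloyl acetal of 3,5-dimethoxybenzaldehyde. The acetal is cut at O1–C2, and the prenyl C–C bond of the phenol leads back to phloroglucinol.
- Forward: rings A and B are bought as benzene rings (phloroglucinol, 3,5-dimethoxybenzaldehyde). Ring A is C-prenylated, silylated and freed at one oxygen, O1–C2 is made by acetal formation, and ring C arises last by a catalytic asymmetric oxa-Povarov (formal 4+2) annulation.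
- Enabling feature: in ring A the ether oxygen O1 on C8a is para to the prenyl-bearing C6, so the ortho carbons C4a and C8 are equivalent and each is ortho/para to the C5 and C7 oxygens. The unit C4a=C8a–O1(+)=C2 is therefore an electron-rich cationic 2-oxadiene with only one possible mode of closure.
- Stereochemistry: C2 is the only stereocenter of the target (R by CIP: O1 > C1' > C3 > H). It is set in the key step by the chiral phosphoramide anion; the C4 center made with it is erased in the next step.

Key step: step 6

Assumption: one enantiomer of the catalyst is taken to deliver the (2R) product; the sense of induction has to be established in the first experiment, which settles the choice.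

**Route**

Step 1
Reactants: 1 phloroglucinol (benzene-1,3,5-triol); 2 prenyl bromide (1-bromo-3-methylbut-2-ene)
Product: 3 2-(3-methylbut-2-en-1-yl)benzene-1,3,5-triol
Conditions: DBU, THF, 0 °C to rt; 1 in threefold excess
Reagents that add atoms: none
Why: C-allylation of the ambident phloroglucinol anion with an allylic bromide and an amidine base is a known reaction type; the three ring CH positions are equivalent, so only one mono-C-prenyl isomer can form, and the excess of 1 should hold back dialkylation.

Step 2
Reactants: 3 2-(3-methylbut-2-en-1-yl)benzene-1,3,5-triol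
Product: 4 2-(3-methylbut-2-en-1-yl)-1,3,5-tris(triisopropylsilyloxy)benzene
Conditions: TIPSOTf (3.3 equiv), 2,6-lutidine, CH2Cl2, 0 °C to rt
Reagents that add atoms: triisopropylsilyl trifluoromethanesulfonate (TIPSOTf), CC(C)[Si](C(C)C)(C(C)C)OS(=O)(=O)C(F)(F)F
Why: Standard O-silylation of phenols with a silyl triflate, which is reactive enough for the two hydroxyls next to the prenyl group, while 2,6-lutidine keeps the alkene away from acid.

Step 3
Reactants: 4 2-(3-methylbut-2-en-1-yl)-1,3,5-tris(triisopropylsilyloxy)benzene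
Product: 5 4-(3-methylbut-2-en-1-yl)-3,5-bis(triisopropylsilyloxy)phenol
Conditions: Bu4NF (1.05 equiv), AcOH (1.05 equiv), THF, −20 to 0 °C, stopped at consumption of 4
Reagents that add atoms: none
Why: Site-selective fluoride desilylation under steric control: the silyl ether para to the prenyl group has two ortho hydrogens whereas each of the other two is flanked by the prenyl CH2, so one equivalent of buffered fluoride at low temperature should cleave the unhindered ether first.

Step 4
Reactants: 6 3,5-dimethoxybenzaldehyde; 7 pivaloyl chloride (2,2-dimethylpropanoyl chloride)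
Product: 8 chloro(3,5-dimethoxyphenyl)methyl 2,2-dimethylpropanoate (racemic)
Conditions: ZnCl2 (5 mol%), CH2Cl2, 0 °C to rt; volatiles removed, used crude
Reagents that add atoms: none
Why: Lewis acid catalysed addition of an acyl chloride across an aromatic aldehyde C=O to the α-chloroalkyl ester is a known reaction; the new center is racemic and is lost again in step 6.

Step 5
Reactants: 5 4-(3-methylbut-2-en-1-yl)-3,5-bis(triisopropylsilyloxy)phenol; 8 chloro(3,5-dimethoxyphenyl)methyl 2,2-dimethylpropanoate
Product: 10 (3,5-dimethoxyphenyl)[4-(3-methylbut-2-en-1-yl)-3,5-bis(triisopropylsilyloxy)phenoxy]methyl 2,2-dimethylpropanoate (racemic), via sodium aryloxide 9 (not isolated)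
Conditions: NaH, THF/DMF, 0 °C; then 8, 0 °C to rt; chromatography on Et3N-deactivated silica
Reagents that add atoms: none
Why: Williamson-type O-alkylation of a phenoxide with an α-chloroalkyl ester (the acyloxyalkylation used to make acyloxyalkyl ethers of phenols); the tert-butyl group shields the ester carbonyl against acyl transfer, and the aryl silyl ethers tolerate the cold, non-nucleophilic base.

Step 6
Reactants: 10 (3,5-dimethoxyphenyl)[4-(3-methylbut-2-en-1-yl)-3,5-bis(triisopropylsilyloxy)phenoxy]methyl 2,2-dimethylpropanoate; 11 benzyl N-vinylcarbamate (benzyl ethenylcarbamate)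
Product: 14 benzyl N-[(2R,4R)-2-(3,5-dimethoxyphenyl)-6-(3-methylbut-2-en-1-yl)-5,7-bis(triisopropylsilyloxy)-3,4-dihydro-2H-chromen-4-yl]carbamate, via aryl oxocarbenium ion 12 (not isolated), via N-acyliminium ion 13 (not isolated)
Conditions: 1,1,1-trifluoro-N-[4-oxido-2,6-bis(2,4,6-triisopropylphenyl)dinaphtho[2,1-d:1',2'-f][1,3,2]dioxaphosphepin-4-yl]methanesulfonamide (10 mol%, antipode giving 14), 11 (1.5 equiv, added slowly), 4 Å molecular sieves, toluene, −60 to −30 °C
Reagents that add atoms: none
Why: Proposed new method: the chiral N-triflyl phosphoramide protonates the pivalate of 10, and its loss gives aryl oxocarbenium ion 12 (the cationic 2-oxadiene C4a=C8a–O1(+)=C2) as a contact ion pair with the chiral anion, which also hydrogen-bonds the N–H of 11; the CH2 terminus of 11 adds to one face of C2 (bond C2–C3) to give N-acyliminium ion 13, and C4a of ring A then attacks C4 (bond C4–C4a) with return of the proton to the catalyst. The closest known reaction types are the Lewis acid promoted oxa-Povarov annulation of aryl oxocarbenium ions with alkenes to racemic chromans and the chiral phosphoric acid catalysed Povarov reaction of N-aryl imines with enecarbamates; an enantioselective oxygen version has not been shown, and the ion-pairing plus N–H hydrogen-bonding model of the aza case is the basis for expecting it. Ring C closes in a stepwise polar (4+2) fashion, the second bond by 6-exo-trig Friedel–Crafts attack on the iminium carbon. C2 is controlled by the catalyst (facial selection within the hydrogen-bonded chiral ion pair); C4 is controlled by the substrate relative to C2 (2,4-cis expected and drawn, of no consequence because C4 loses its substituent in step 7). The step needs ionisation towards the aryloxy-stabilised cation (pivalate is a far better leaving group and far poorer donor than the aryloxide), attack by 11 and not by the prenyl alkene (the enecarbamate is much the stronger π-nucleophile and is delivered by the catalyst), six-ring closure onto ring A and not five-ring closure onto ring B (ring A is the stronger nucleophile and the chroman transition state is unstrained), and a single regiochemistry of closure (C4a and C8 are equivalent by the local symmetry of ring A).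

Step 7
Reactants: 14 benzyl N-[(2R,4R)-2-(3,5-dimethoxyphenyl)-6-(3-methylbut-2-en-1-yl)-5,7-bis(triisopropylsilyloxy)-3,4-dihydro-2H-chromen-4-yl]carbamate
Product: 15 (2R)-2-(3,5-dimethoxyphenyl)-6-(3-methylbut-2-en-1-yl)-5,7-bis(triisopropylsilyloxy)-3,4-dihydro-2H-chromene
Conditions: Et3SiH (4 equiv), TMSOTf (0.3 equiv), CH2Cl2, −78 to −30 °C; aq. NaHCO3
Reagents that add atoms: none
Why: Ionic hydrogenolysis of an activated benzylic C–N bond: the silyl triflate activates the carbamate, C4 ionises readily because the cation is ortho and para to the three oxygen donors of ring A (as in acid cleavage of 2,4,6-trialkoxybenzyl carbamates and silane reduction of flavan-4-ol derivatives), and Et3SiH delivers hydride while regenerating a silyl triflate; both C4 epimers converge, C2 has only meta-methoxy groups on ring B and should not ionise, and without a Brønsted acid the prenyl alkene should stay untouched.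

Step 8
Reactants: 15 (2R)-2-(3,5-dimethoxyphenyl)-6-(3-methylbut-2-en-1-yl)-5,7-bis(triisopropylsilyloxy)-3,4-dihydro-2H-chromene
Product: 16 (2R)-2-(3,5-dimethoxyphenyl)-6-(3-methylbut-2-en-1-yl)-3,4-dihydro-2H-chromene-5,7-diol
Conditions: Bu4NF (2.5 equiv), AcOH (2.5 equiv), THF, 0 °C to rt, under argon
Reagents that add atoms: none
Why: Fluoride cleavage of aryl silyl ethers; acetic acid buffering keeps the electron-rich diphenol from phenoxide oxidation, and no strong acid is present that could cyclise the prenyl group onto a neighbouring hydroxyl or ionise C2.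

**Compound list**

1 | phloroglucinol (benzene-1,3,5-triol) | Oc1cc(O)cc(O)c1 | starting material
2 | prenyl bromide (1-bromo-3-methylbut-2-ene) | CC(C)=CCBr | starting material
3 | 2-(3-methylbut-2-en-1-yl)benzene-1,3,5-triol | CC(C)=CCc1c(O)cc(O)cc1O | intermediate
4 | 2-(3-methylbut-2-en-1-yl)-1,3,5-tris(triisopropylsilyloxy)benzene | CC(C)=CCc1c(O[Si](C(C)C)(C(C)C)C(C)C)cc(O[Si](C(C)C)(C(C)C)C(C)C)cc1O[Si](C(C)C)(C(C)C)C(C)C | intermediate
5 | 4-(3-methylbut-2-en-1-yl)-3,5-bis(triisopropylsilyloxy)phenol | CC(C)=CCc1c(O[Si](C(C)C)(C(C)C)C(C)C)cc(O)cc1O[Si](C(C)C)(C(C)C)C(C)C | intermediate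
6 | 3,5-dimethoxybenzaldehyde | COc1cc(OC)cc(C=O)c1 | starting material
7 | pivaloyl chloride (2,2-dimethylpropanoyl chloride) | CC(C)(C)C(=O)Cl | starting material
8 | chloro(3,5-dimethoxyphenyl)methyl 2,2-dimethylpropanoate (racemic) | COc1cc(OC)cc(C(Cl)OC(=O)C(C)(C)C)c1 | intermediate
9 | sodium 4-(3-methylbut-2-en-1-yl)-3,5-bis(triisopropylsilyloxy)phenoxide (not isolated) | CC(C)=CCc1c(O[Si](C(C)C)(C(C)C)C(C)C)cc([O-])cc1O[Si](C(C)C)(C(C)C)C(C)C.[Na+] | intermediate
10 | (3,5-dimethoxyphenyl)[4-(3-methylbut-2-en-1-yl)-3,5-bis(triisopropylsilyloxy)phenoxy]methyl 2,2-dimethylpropanoate (racemic) | COc1cc(OC)cc(C(OC(=O)C(C)(C)C)Oc2cc(O[Si](C(C)C)(C(C)C)C(C)C)c(CC=C(C)C)c(O[Si](C(C)C)(C(C)C)C(C)C)c2)c1 | intermediate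
11 | benzyl N-vinylcarbamate (benzyl ethenylcarbamate) | C=CNC(=O)OCc1ccccc1 | starting material
12 | (3,5-dimethoxybenzylidene)[4-(3-methylbut-2-en-1-yl)-3,5-bis(triisopropylsilyloxy)phenyl]oxonium, aryl oxocarbenium ion paired with the catalyst anion (not isolated) | COc1cc(OC)cc(C=[O+]c2cc(O[Si](C(C)C)(C(C)C)C(C)C)c(CC=C(C)C)c(O[Si](C(C)C)(C(C)C)C(C)C)c2)c1 | intermediate
13 | (benzyloxycarbonyl){(3R)-3-(3,5-dimethoxyphenyl)-3-[4-(3-methylbut-2-en-1-yl)-3,5-bis(triisopropylsilyloxy)phenoxy]propylidene}iminium, N-acyliminium ion paired with the catalyst anion (not isolated) | COc1cc(OC)cc([C@@H](CC=[NH+]C(=O)OCc3ccccc3)Oc2cc(O[Si](C(C)C)(C(C)C)C(C)C)c(CC=C(C)C)c(O[Si](C(C)C)(C(C)C)C(C)C)c2)c1 | intermediate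
14 | benzyl N-[(2R,4R)-2-(3,5-dimethoxyphenyl)-6-(3-methylbut-2-en-1-yl)-5,7-bis(triisopropylsilyloxy)-3,4-dihydro-2H-chromen-4-yl]carbamate (2,4-cis drawn; a 2,4-trans epimer would converge in step 7) | COc1cc(OC)cc([C@H]2C[C@@H](NC(=O)OCc4ccccc4)c3c(cc(O[Si](C(C)C)(C(C)C)C(C)C)c(CC=C(C)C)c3O[Si](C(C)C)(C(C)C)C(C)C)O2)c1 | intermediate
15 | (2R)-2-(3,5-dimethoxyphenyl)-6-(3-methylbut-2-en-1-yl)-5,7-bis(triisopropylsilyloxy)-3,4-dihydro-2H-chromene | COc1cc(OC)cc([C@H]2CCc3c(cc(O[Si](C(C)C)(C(C)C)C(C)C)c(CC=C(C)C)c3O[Si](C(C)C)(C(C)C)C(C)C)O2)c1 | intermediate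
16 | (2R)-2-(3,5-dimethoxyphenyl)-6-(3-methylbut-2-en-1-yl)-3,4-dihydro-2H-chromene-5,7-diol | COc1cc(OC)cc([C@H]2CCc3c(cc(O)c(CC=C(C)C)c3O)O2)c1 | target

**Count**

Total step count: 8. Longest linear sequence: 7 steps (steps 1, 2, 3, 5, 6, 7, 8, from phloroglucinol); step 4 is the side branch.

**Steps most likely to fail**

1. Step 6 (Proposed new method). What may go wrong: weak enantiofacial discrimination within the ion pair, acid-induced self-condensation of the enecarbamate outrunning ionisation of the acetal, or five-ring closure onto ring B. The fallback uses known chemistry only, sets out from 5 and comes back at 15, and forms O1–C2 last.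
   - Ortho-formylation of phenol 5 (MgCl2, Et3N, paraformaldehyde, MeCN, reflux; the two ortho positions are equivalent) should give 6-hydroxy-3-(3-methylbut-2-en-1-yl)-2,4-bis(triisopropylsilyloxy)benzaldehyde F1.
   - Wittig olefination with 1-(3,5-dimethoxyphenyl)-2-(triphenylphosphoranylidene)ethanone (toluene, 80 °C) should give (E)-1-(3,5-dimethoxyphenyl)-3-[6-hydroxy-3-(3-methylbut-2-en-1-yl)-2,4-bis(triisopropylsilyloxy)phenyl]prop-2-en-1-one F2.
   - Conjugate reduction with [(Ph3P)CuH]6 (toluene, rt), which leaves the prenyl alkene alone, should give 1-(3,5-dimethoxyphenyl)-3-[6-hydroxy-3-(3-methylbut-2-en-1-yl)-2,4-bis(triisopropylsilyloxy)phenyl]propan-1-one F3.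
   - Asymmetric transfer hydrogenation (RuCl[(S,S)-TsDPEN](p-cymene), HCO2H/Et3N) should give (1S)-1-(3,5-dimethoxyphenyl)-3-[6-hydroxy-3-(3-methylbut-2-en-1-yl)-2,4-bis(triisopropylsilyloxy)phenyl]propan-1-ol F4.
   - Mitsunobu cyclisation (PPh3, DIAD, THF, 0 °C) closes O1–C2 with inversion and should give (2R)-15.

2. Step 3. What may go wrong: insufficient discrimination between the hindered and unhindered silyl ethers, and cleavage running on to diols. The fallback replaces site-selective desilylation by site-selective acylation, sets out from 3 and comes back at 5.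
   - Triol 3 with pivaloyl chloride 7 (1.0 equiv, pyridine, CH2Cl2, −40 °C) should be acylated at the hydroxyl that has no ortho substituent, giving 3,5-dihydroxy-4-(3-methylbut-2-en-1-yl)phenyl 2,2-dimethylpropanoate F5.
   - Silylation of the two remaining hydroxyls (TIPSOTf, 2,6-lutidine, CH2Cl2) should give 4-(3-methylbut-2-en-1-yl)-3,5-bis(triisopropylsilyloxy)phenyl 2,2-dimethylpropanoate F6.
   - Reductive removal of the pivalate with i-Bu2AlH (CH2Cl2, −78 °C), which spares aryl silyl ethers, should give 5.

3. Step 7. What may go wrong: loss of a proton from the C4 cation (elimination to the chromene) competing with hydride capture, or protonation of the prenyl alkene by adventitious triflic acid. The fallback accepts the elimination and then reduces chemoselectively; it sets out from 14 and comes back at 15.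
   - Heating 14 with pyridinium p-toluenesulfonate (cat.) in toluene (80 °C, dark) should eliminate the carbamate and give (2R)-2-(3,5-dimethoxyphenyl)-6-(3-methylbut-2-en-1-yl)-5,7-bis(triisopropylsilyloxy)-2H-chromene F7.
   - Diimide generated from 2-nitrobenzenesulfonylhydrazide and Et3N (CH2Cl2, rt) should reduce the cis-disubstituted styrenic C3=C4 bond in preference to the trisubstituted prenyl alkene and give 15.

**Further compounds**

F1 | step 6 | 6-hydroxy-3-(3-methylbut-2-en-1-yl)-2,4-bis(triisopropylsilyloxy)benzaldehyde | CC(C)=CCc1c(O[Si](C(C)C)(C(C)C)C(C)C)c(C=O)c(O)cc1O[Si](C(C)C)(C(C)C)C(C)C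
F2 | step 6 | (E)-1-(3,5-dimethoxyphenyl)-3-[6-hydroxy-3-(3-methylbut-2-en-1-yl)-2,4-bis(triisopropylsilyloxy)phenyl]prop-2-en-1-one | COc1cc(OC)cc(C(=O)/C=C/c2c(O)cc(O[Si](C(C)C)(C(C)C)C(C)C)c(CC=C(C)C)c2O[Si](C(C)C)(C(C)C)C(C)C)c1
F3 | step 6 | 1-(3,5-dimethoxyphenyl)-3-[6-hydroxy-3-(3-methylbut-2-en-1-yl)-2,4-bis(triisopropylsilyloxy)phenyl]propan-1-one | COc1cc(OC)cc(C(=O)CCc2c(O)cc(O[Si](C(C)C)(C(C)C)C(C)C)c(CC=C(C)C)c2O[Si](C(C)C)(C(C)C)C(C)C)c1
F4 | step 6 | (1S)-1-(3,5-dimethoxyphenyl)-3-[6-hydroxy-3-(3-methylbut-2-en-1-yl)-2,4-bis(triisopropylsilyloxy)phenyl]propan-1-ol | COc1cc(OC)cc([C@@H](O)CCc2c(O)cc(O[Si](C(C)C)(C(C)C)C(C)C)c(CC=C(C)C)c2O[Si](C(C)C)(C(C)C)C(C)C)c1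
F5 | step 3 | 3,5-dihydroxy-4-(3-methylbut-2-en-1-yl)phenyl 2,2-dimethylpropanoate | CC(C)=CCc1c(O)cc(OC(=O)C(C)(C)C)cc1O
F6 | step 3 | 4-(3-methylbut-2-en-1-yl)-3,5-bis(triisopropylsilyloxy)phenyl 2,2-dimethylpropanoate | CC(C)=CCc1c(O[Si](C(C)C)(C(C)C)C(C)C)cc(OC(=O)C(C)(C)C)cc1O[Si](C(C)C)(C(C)C)C(C)C
F7 | step 7 | (2R)-2-(3,5-dimethoxyphenyl)-6-(3-methylbut-2-en-1-yl)-5,7-bis(triisopropylsilyloxy)-2H-chromene | COc1cc(OC)cc([C@H]2C=Cc3c(cc(O[Si](C(C)C)(C(C)C)C(C)C)c(CC=C(C)C)c3O[Si](C(C)C)(C(C)C)C(C)C)O2)c1
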